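Ring B, the isopropyl-bearing cyclohexane (C5, C6, C7, C8, C9, C10; eudesmane numbering), is closed last by an intramolecular aldol addition that joins C9 to the quaternary ring-fusion carbon C10, exploiting the 1,3-relationship of the C9 hydroxyl and the C1 oxygen across C10. The precursor is a monocyclic ring A silyl enol ether that already carries the complete styryl orthoester cage (O4, O6, O15) and a C6–C9 chain ending in an aldehyde. The rigid cage holds this chain equatorial, so only the trans-fused, all-chair ketol is a stable product; C9 and C10 are set together. Ring A comes from a Diels–Alder reaction, and every stereocentre is relayed from one reagent-controlled allylboration.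

Key step: step 12

Remark on numbering: locants C1–C15 are those of the eudesmane skeleton of the target (ring A: C1, C2, C3, C4, C5, C10; ring B: C5, C6, C7, C8, C9, C10; C14 = methyl on C10; C15 = CH2O on C4; isopropyl on C7) and are kept for all precursors.
Assumption: trimethyl orthocinnamate 15 is not taken as a catalogue reagent and is prepared in step 8.

Step 1
Reactants: 1 2,3-dimethylfuran
Product: 3 (2E)-3-methyl-4-oxopent-2-enal, via (2Z)-3-methyl-4-oxopent-2-enal 2 (not isolated)
Conditions: NBS, NaHCO3, acetone/H2O, −15 °C; then pyridine, 23 °C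
Reagents that add atoms: water, O
Why: oxidative ring opening of the furan (bromination at the free α-position, then hydrolysis) should give the cis 4-oxo-enal, which pyridine isomerises to the trans isomer; no stereocentre is formed.

Step 2
Reactants: 3 (2E)-3-methyl-4-oxopent-2-enal; 4 (2E)-4-methylpent-2-ene
Product: 5 (3E,5R,6R)-5-hydroxy-3-methyl-6-(propan-2-yl)octa-3,7-dien-2-one
Conditions: 4, KOtBu, n-BuLi, THF, −78 to −45 °C; (+)-Ipc2BOMe (Ipc = isopinocampheyl), −78 °C; BF3·OEt2; then 3, −78 °C; ethanolamine work-up
Reagents that add atoms: none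
Why: γ-substituted allylboration with a diisopinocampheylborane through a closed chair-like six-membered transition state, in which the E-allyl unit gives the anti C6/C7 relationship, the (+)-Ipc2B group directs attack to the re face of the aldehyde (C6) and the aldehyde reacts in preference to the enone carbonyl.

Step 3
Reactants: 5 (3E,5R,6R)-5-hydroxy-3-methyl-6-(propan-2-yl)octa-3,7-dien-2-one
Product: 6 (3E,5R,6R)-3-methyl-2-oxo-6-(propan-2-yl)octa-3,7-dien-5-yl benzoate
Conditions: BzCl, pyridine, DMAP (cat.), CH2Cl2, 0 °C
Reagents that add atoms: benzoyl chloride, O=C(Cl)c1ccccc1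
Why: acylation of the secondary alcohol protects O6 as an ester that step 7 removes together with the second benzoate; no stereocentre is touched.

Step 4
Reactants: 6 (3E,5R,6R)-3-methyl-2-oxo-6-(propan-2-yl)octa-3,7-dien-5-yl benzoate
Product: 7 (3E,5R,6R)-3-methyl-6-(propan-2-yl)-2-{[tri(propan-2-yl)silyl]oxy}octa-1,3,7-trien-5-yl benzoate
Conditions: iPr3SiOTf, Et3N, CH2Cl2, −78 to 0 °C
Reagents that add atoms: triisopropylsilyl trifluoromethanesulfonate, CC(C)[Si](C(C)C)(C(C)C)OS(=O)(=O)C(F)(F)F
Why: soft enolisation of the methyl ketone, whose only α-hydrogens are on the methyl group, should give the cross-conjugated 2-silyloxy diene as a robust silyl enol ether; stereocentres are untouched.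

Step 5
Reactants: 8 2,2-dimethyl-1,3-dioxan-5-one
Product: 9 2,2-dimethyl-4H-1,3-dioxin-5-yl benzoate
Conditions: KN(SiMe3)2, THF, −78 °C; then BzCl
Reagents that add atoms: benzoyl chloride, O=C(Cl)c1ccccc1
Why: O-acylation of the potassium enolate gives the enol benzoate, a storable precursor of 2-(benzoyloxy)acrolein; no stereocentre.

Step 6
Reactants: 7 (3E,5R,6R)-3-methyl-6-(propan-2-yl)-2-{[tri(propan-2-yl)silyl]oxy}octa-1,3,7-trien-5-yl benzoate; 9 2,2-dimethyl-4H-1,3-dioxin-5-yl benzoate
Product: 11 (1S,2R)-2-[(1R,2R)-1-(benzoyloxy)-2-(propan-2-yl)but-3-en-1-yl]-1-formyl-3-methyl-4-{[tri(propan-2-yl)silyl]oxy}cyclohex-3-en-1-yl benzoate, via 2-(benzoyloxy)prop-2-enal 10 (not isolated)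
Conditions: toluene, 110 °C, sealed tube, BHT (cat.)
Reagents that add atoms: none
Why: retro-hetero-Diels–Alder loss of acetone from 9 releases acrolein 10, which should add to the 2-silyloxy diene in a Diels–Alder reaction with para regiochemistry (ring A: bonds C2–C3 and C4–C5), the endo formyl group placing C15 cis to the C6 chain (C4) and 1,3-allylic strain (C6–H eclipsing C5=C10 toward the C10 methyl) directing the dienophile anti to the branched C7 substituent (C5).

Step 7
Reactants: 11 the Diels–Alder adduct
Product: 12 (1S,2R)-1-(hydroxymethyl)-2-[(1R,2R)-1-hydroxy-2-(propan-2-yl)but-3-en-1-yl]-3-methyl-4-{[tri(propan-2-yl)silyl]oxy}cyclohex-3-en-1-ol (4,6,15-triol)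
Conditions: LiAlH4, THF, 0 °C; NaOH (aq) work-up
Reagents that add atoms: none
Why: hydride reduction of the formyl group and reductive cleavage of both benzoates should give the triol in one operation, the silyl enol ether and the alkenes being inert; no new stereocentre.

Step 8
Reactants: 13 (2E)-3-phenylprop-2-enenitrile (cinnamonitrile)
Product: 15 [(1E)-3,3,3-trimethoxyprop-1-en-1-yl]benzene (trimethyl orthocinnamate), via methyl cinnamimidate hydrochloride 14 (not isolated)
Conditions: HCl (g), MeOH (1.1 equiv), Et2O, 0 °C; then MeOH (excess), hexane, 23 °C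
Reagents that add atoms: methanol, CO
Why: Pinner reaction, in which HCl-promoted addition of methanol to the nitrile gives the imidate hydrochloride and its methanolysis gives the orthoester with the E alkene retained.

Step 9
Reactants: 12 the 4,6,15-triol; 15 trimethyl orthocinnamate
Product: 16 4,6,15-O-[(2E)-3-phenylprop-2-en-1-ylidyne] orthoester of 12 (2,7,8-trioxabicyclo[3.2.1]octane cage; ring A silyl enol ether and C7 vinyl group retained)
Conditions: 15 (1.5 equiv), PPTS (5 mol %), 4 Å molecular sieves, CH2Cl2, 23 °C; Et3N quench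
Reagents that add atoms: none
Why: acid-catalysed orthoester exchange of the 1,2,4-triol (O15, O4, O6) should close the bicyclic cage with loss of three methanol, the configuration at the orthoester carbon being dictated by the cage and C7 and C10 lying equatorial on its dioxane chair.

Step 10
Reactants: 16 the cage orthoester
Product: 17 primary alcohol (C8H2–C9H2OH in place of the vinyl group of 16)
Conditions: 9-borabicyclo[3.3.1]nonane (9-BBN), THF, 0 to 23 °C; then H2O2, NaOH (aq), 0 °C
Reagents that add atoms: hydrogen peroxide, OO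
Why: anti-Markovnikov hydroboration–oxidation, the bulky borane selecting the terminal monosubstituted alkene over the styryl and the tetrasubstituted enol ether double bonds; no stereocentre is formed.

Step 11
Reactants: 17 the primary alcohol
Product: 18 aldehyde (C9 formyl; silyl enol ether and cage retained)
Conditions: Pr4N[RuO4] (5 mol %), NMO, 4 Å molecular sieves, CH2Cl2, 23 °C
Reagents that add atoms: none
Why: catalytic perruthenate oxidation of the primary alcohol to the aldehyde under non-acidic conditions that spare the orthoester and the silyl enol ether.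

Step 12
Reactants: 18 the aldehyde
Product: 20 (4S,5R,6R,7S,9R,10R)-9-hydroxy-4,6,15-O-[(2E)-3-phenylprop-2-en-1-ylidyne]eudesman-1-one (trans-fused ketol), via tetrabutylammonium enolate 19 (not isolated)
Conditions: Bu4NF (1.1 equiv), THF (0.005 M), −20 to 23 °C, 12 h; NH4Cl (aq), 0 °C
Reagents that add atoms: none
Why: Fluoride removes the silyl group and unveils the enolate regiospecifically at C1–C10, which adds to the C9 aldehyde in a reversible intramolecular aldol addition (closest known type: fluoride-mediated intramolecular aldol of silyl enol ether aldehydes). Ring B closes in a 6-(enolexo)-exo-trig mode by forming the C9–C10 bond. The quaternary C10 is controlled by the orthoester cage: it locks ring A and holds C6–C7 equatorial with H5 and H6 antiperiplanar, so ring B can be a chair only when C9 is equatorial on ring A (trans fusion, C14 axial), whereas the cis-fused ketol would need a twist-boat ring B and should be drained by retro-aldol equilibration. C9 is controlled by the axial C7 isopropyl group, which disfavours an axial C9–O bond (1,3-diaxial), leaving the equatorial hydroxyl, which can also hydrogen-bond to the C1 carbonyl. The selectivity needed is thermodynamic (closed over open, trans over cis) and positional (C10 over C2 or C8 enolates): closure from C2 would give an eight-membered ring, the C8 enolate cannot reach C1 because the cage keeps the chain equatorial, and the quaternary C10 rules out dehydration.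

Step 13
Reactants: 20 the trans-fused ketol
Product: 21 (1S,4S,5R,6R,7S,9R,10S)-4,6,15-O-[(2E)-3-phenylprop-2-en-1-ylidyne]eudesmane-1,4,6,9,15-pentol (target)
Conditions: NaBH4, MeOH/THF, −20 °C
Reagents that add atoms: none
Why: NaBH4 reduction of the C1 ketone, in which hydride should attack axially from the face opposite the axial C14 methyl and give the equatorial C1 alcohol syn to the C9 hydroxyl.

Compound list
1 | 2,3-dimethylfuran | Cc1occc1C | starting material
2 | (2Z)-3-methyl-4-oxopent-2-enal | CC(=O)/C(C)=C\C=O | intermediate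
3 | (2E)-3-methyl-4-oxopent-2-enal | CC(=O)/C(C)=C/C=O | intermediate
4 | (2E)-4-methylpent-2-ene | C/C=C/C(C)C | starting material
5 | (3E,5R,6R)-5-hydroxy-3-methyl-6-(propan-2-yl)octa-3,7-dien-2-one | CC(=O)/C(C)=C/[C@H](O)[C@H](C(C)C)C=C | intermediate
6 | (3E,5R,6R)-3-methyl-2-oxo-6-(propan-2-yl)octa-3,7-dien-5-yl benzoate | CC(=O)/C(C)=C/[C@H](OC(=O)c1ccccc1)[C@H](C(C)C)C=C | intermediate
7 | (3E,5R,6R)-3-methyl-6-(propan-2-yl)-2-{[tri(propan-2-yl)silyl]oxy}octa-1,3,7-trien-5-yl benzoate | C=C(O[Si](C(C)C)(C(C)C)C(C)C)/C(C)=C/[C@H](OC(=O)c1ccccc1)[C@H](C(C)C)C=C | intermediate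
8 | 2,2-dimethyl-1,3-dioxan-5-one | CC1(C)OCC(=O)CO1 | starting material
9 | 2,2-dimethyl-4H-1,3-dioxin-5-yl benzoate | CC1(C)OCC(OC(=O)c2ccccc2)=CO1 | intermediate
10 | 2-(benzoyloxy)prop-2-enal | C=C(OC(=O)c1ccccc1)C=O | intermediate
11 | (1S,2R)-2-[(1R,2R)-1-(benzoyloxy)-2-(propan-2-yl)but-3-en-1-yl]-1-formyl-3-methyl-4-{[tri(propan-2-yl)silyl]oxy}cyclohex-3-en-1-yl benzoate | CC1=C(O[Si](C(C)C)(C(C)C)C(C)C)CC[C@@](OC(=O)c2ccccc2)(C=O)[C@H]1[C@H](OC(=O)c2ccccc2)[C@H](C(C)C)C=C | intermediate
12 | (1S,2R)-1-(hydroxymethyl)-2-[(1R,2R)-1-hydroxy-2-(propan-2-yl)but-3-en-1-yl]-3-methyl-4-{[tri(propan-2-yl)silyl]oxy}cyclohex-3-en-1-ol | CC1=C(O[Si](C(C)C)(C(C)C)C(C)C)CC[C@@](O)(CO)[C@H]1[C@H](O)[C@H](C(C)C)C=C | intermediate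
13 | (2E)-3-phenylprop-2-enenitrile | N#C/C=C/c1ccccc1 | starting material
14 | methyl (2E)-3-phenylprop-2-enimidate hydrochloride | COC(=[NH2+])/C=C/c1ccccc1.[Cl-] | intermediate
15 | [(1E)-3,3,3-trimethoxyprop-1-en-1-yl]benzene (trimethyl orthocinnamate) | COC(OC)(OC)/C=C/c1ccccc1 | intermediate
16 | 4,6,15-O-[(2E)-3-phenylprop-2-en-1-ylidyne] orthoester of 12 (4S,5R,6R,7R; ring A silyl enol ether, C7 vinyl) | C=C[C@@H](C(C)C)[C@H]1O[C@]2(/C=C/c3ccccc3)OC[C@]3(O2)CCC(O[Si](C(C)C)(C(C)C)C(C)C)=C(C)[C@H]13 | intermediate
17 | C9 primary alcohol derived from 16 (4S,5R,6R,7S) | OCC[C@@H](C(C)C)[C@H]1O[C@]2(/C=C/c3ccccc3)OC[C@]3(O2)CCC(O[Si](C(C)C)(C(C)C)C(C)C)=C(C)[C@H]13 | intermediate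
18 | C9 aldehyde derived from 17 (4S,5R,6R,7S) | O=CC[C@@H](C(C)C)[C@H]1O[C@]2(/C=C/c3ccccc3)OC[C@]3(O2)CCC(O[Si](C(C)C)(C(C)C)C(C)C)=C(C)[C@H]13 | intermediate
19 | tetrabutylammonium C1–C10 enolate of the desilylated aldehyde | O=CC[C@@H](C(C)C)[C@H]1O[C@]2(/C=C/c3ccccc3)OC[C@]3(O2)CCC([O-])=C(C)[C@H]13.CCCC[N+](CCCC)(CCCC)CCCC | intermediate
20 | (4S,5R,6R,7S,9R,10R)-9-hydroxy-4,6,15-O-[(2E)-3-phenylprop-2-en-1-ylidyne]eudesman-1-one | CC(C)[C@@H]1C[C@@H](O)[C@@]2(C)[C@@H]3[C@@H]1O[C@]1(/C=C/c4ccccc4)OC[C@@]3(CCC2=O)O1 | intermediate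
21 | (1S,4S,5R,6R,7S,9R,10S)-4,6,15-O-[(2E)-3-phenylprop-2-en-1-ylidyne]eudesmane-1,4,6,9,15-pentol (CNP0252898.2) | CC(C)[C@@H]1C[C@@H](O)[C@@]2(C)[C@@H]3[C@@H]1O[C@]1(/C=C/c4ccccc4)OC[C@@]3(CC[C@@H]2O)O1 | target

Total step count: 13. Longest linear sequence: 11 steps (steps 1, 2, 3, 4, 6, 7, 9, 10, 11, 12, 13); steps 5 and 8 are side branches.

Steps most likely to fail

Step 12 is the riskiest. The aldol equilibrium may not lie far enough on the side of the closed ketol (retro-aldol back to the keto aldehyde during reaction or work-up), or equilibration of a kinetically formed cis-fused ketol to the trans-fused one may be slow. The fallback keeps the same bond but replaces the equilibrating free enolate by a reductively generated, chelated metal enolate. It sets out from 18: NBS in THF at −78 °C should convert the silyl enol ether into the α-bromo ketone F1 (C10 epimers, immaterial). SmI2 in THF at −78 °C then cleaves the C–Br bond to a samarium enolate fixed at C10, and Reformatsky-type addition to the C9 aldehyde gives a chelated samarium aldolate that should not revert at this temperature. Protonation returns to the route at 20.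

Step 6 comes second. Incomplete endo preference of the α-acyloxy acrolein (formyl versus benzoyloxy under the diene) would erode the configuration of the quaternary C4, and the allylic benzoate may partly ionise at 110 °C. The fallback introduces the C4 oxygen after the cycloaddition. It sets out from 7: Diels–Alder reaction with acrolein (toluene, 60 °C) should give the ring A aldehyde F2, in which C4 is still enolisable so that endo/exo control no longer matters. Deprotonation with KN(SiMe3)2 at −78 °C and oxidation of the aldehyde enolate with 2-(phenylsulfonyl)-3-phenyloxaziridine, from the face anti to the C5 side chain, gives the α-hydroxy aldehyde F3. LiAlH4 then reduces the formyl group and cleaves the C6 benzoate, returning to the route at 12.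

Step 9 comes third. PPTS and the methanol released may protodesilylate the silyl enol ether, or the exchange may stop at a monocyclic mixed methyl orthoester. The fallback avoids acid altogether and sets out from 12. N,N-dimethylcinnamamide is O-methylated with Me3OBF4 and treated with NaOMe to give N,N-dimethylcinnamamide dimethyl acetal F4. Heated with triol 12 in toluene at 80 °C, F4 should exchange under neutral conditions with loss of methanol and dimethylamine, returning to the route at 16.

Further compounds
F1 | step 12 | α-bromo ketone from 18 (C10 bromide, mixture of C10 epimers; C9 aldehyde and cage retained) | O=CC[C@@H](C(C)C)[C@H]1O[C@]2(/C=C/c3ccccc3)OC[C@]3(O2)CCC(=O)C(C)(Br)[C@H]13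
F2 | step 6 | acrolein cycloadduct of 7 (C4–H formyl compound, mixture of C4 epimers) | CC1=C(O[Si](C(C)C)(C(C)C)C(C)C)CCC(C=O)[C@H]1[C@H](OC(=O)c2ccccc2)[C@H](C(C)C)C=C
F3 | step 6 | α-hydroxy aldehyde (4S) obtained by enolate oxidation of F2 | CC1=C(O[Si](C(C)C)(C(C)C)C(C)C)CC[C@@](O)(C=O)[C@H]1[C@H](OC(=O)c2ccccc2)[C@H](C(C)C)C=C
F4 | step 9 | (2E)-1,1-dimethoxy-N,N-dimethyl-3-phenylprop-2-en-1-amine (N,N-dimethylcinnamamide dimethyl acetal) | COC(OC)(N(C)C)/C=C/c1ccccc1
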